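**Plan**

- Retrosynthesis: the first cut is the bond between the central (secondary) nitrogen and the neighbouring CH2 of the three-carbon arm, which gives a 3-amidopropanal and butane-1,4-diamine. The aldehyde is then masked as a diethyl acetal, and the amide C–N bond and the indole C3–C(=O) bond are cut last, leading to 6-bromoindole, oxalyl chloride and 3,3-diethoxypropan-1-amine.
- Enabling feature: in the chain N–(CH2)3–N–(CH2)4–N the acylated nitrogen sits on the three-carbon arm and the free NH2 on the four-carbon arm. The first cut therefore releases a diamine whose two nitrogens are equivalent, and the three nitrogens are told apart without a protecting group.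
- Forward order: no ring is formed (the indole bicycle is purchased). The chain is joined linearly by C3 glyoxylation and amidation in one flask, acetal hydrolysis, then reductive amination with the diamine.
- Stereochemistry: the target has no stereocentre and no stereogenic double bond, so nothing has to be set or preserved.

Key step: step 3

Remark on the chemistry: the target is drawn and counted as the free base. If preferred for storage it can be kept as its bis(trifluoroacetate), which is the same compound in protonated form.

**Step 1**
Reactants: 1 6-bromo-1H-indole; 2 3,3-diethoxypropan-1-amine
Product: 4 2-(6-bromo-1H-indol-3-yl)-N-(3,3-diethoxypropyl)-2-oxoacetamide, via glyoxylyl chloride 3 (not isolated)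
Conditions: (COCl)2 (1.2 equiv), Et2O, 0 °C → rt; volatiles removed in the same flask; then 2 (1.2 equiv), Et3N (3 equiv), THF, 0 °C → rt
Reagents that add atoms: oxalyl chloride, ClC(=O)C(=O)Cl
Why: The pyrrole C3 of 1 is nucleophilic enough for an uncatalysed Friedel–Crafts-type acylation by oxalyl chloride, which stops at the mono-acyl chloride 3 because the product is deactivated, and the primary amine of 2 then undergoes Schotten–Baumann-type aminolysis of 3 under basic conditions (Et3N) that leave the diethyl acetal untouched.

**Step 2**
Reactants: 4 2-(6-bromo-1H-indol-3-yl)-N-(3,3-diethoxypropyl)-2-oxoacetamide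
Product: 5 2-(6-bromo-1H-indol-3-yl)-2-oxo-N-(3-oxopropyl)acetamide
Conditions: 1 M aq HCl/THF (1:1), rt; cold aq NaHCO3 work-up, EtOAc; concentrated without heating and used at once
Reagents that add atoms: water, O
Why: Acid-catalysed acetal hydrolysis through the oxocarbenium ion is fast at room temperature in dilute aqueous acid, to which the glyoxamide, the indole N–H and the aryl bromide are inert, and the aldehyde is taken on at once because β-amido aldehydes slowly self-condense on storage.

**Step 3**
Reactants: 5 2-(6-bromo-1H-indol-3-yl)-2-oxo-N-(3-oxopropyl)acetamide; 6 butane-1,4-diamine
Product: 8 didemnidine B (N-{3-[(4-aminobutyl)amino]propyl}-2-(6-bromo-1H-indol-3-yl)-2-oxoacetamide), via aldimine 7 (not isolated)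
Conditions: 6 (10 equiv), 3 Å molecular sieves, THF, 0 °C, slow addition of 5; then AcOH, NaBH(OAc)3 (2.5 equiv), 0 °C → rt; aq K2CO3 work-up, excess 6 removed under high vacuum; C18 chromatography, H2O/MeOH/NH3
Reagents that add atoms: none
Why: One amino group of 6 adds to the aldehyde of 5 to give a hemiaminal that loses water to aldimine 7 (in equilibrium with its seven-membered cyclic aminal, which reopens to the same iminium ion), and AcOH-protonated 7 accepts hydride from NaBH(OAc)3 to form the bond between the central nitrogen and the propyl CH2. The closest known reaction type is the direct reductive amination of an aliphatic aldehyde with a primary amine by NaBH(OAc)3 (Borch-type reductive amination), which is commonly run with an excess of a symmetric diamine to obtain the mono-alkylated product. No ring is closed and no stereocentre is created, so neither a mode of closure nor a stereocontrolling element is involved. The step needs chemoselectivity for the aldehyde over the C3 keto group; the substrate supplies it because that carbonyl is deactivated by donation from the indole nitrogen through C2=C3 and therefore condenses sluggishly, while NaBH(OAc)3 reduces iminium ions far faster than ketones. It also needs mono-alkylation, which the tenfold excess of 6 and the slow addition of 5 should secure; no regiochemical question arises because the two amino groups of 6 are equivalent by symmetry and the amide nitrogen was placed on the three-carbon arm in step 1. The cold, weakly acidic medium should also trap the β-amido aldehyde as the imine before it can undergo aldol self-condensation.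

**Compound list**

1 | 6-bromo-1H-indole | Brc1ccc2cc[nH]c2c1 | starting material
2 | 3,3-diethoxypropan-1-amine | CCOC(CCN)OCC | starting material
3 | 2-(6-bromo-1H-indol-3-yl)-2-oxoacetyl chloride | O=C(Cl)C(=O)c1c[nH]c2cc(Br)ccc12 | intermediate
4 | 2-(6-bromo-1H-indol-3-yl)-N-(3,3-diethoxypropyl)-2-oxoacetamide | CCOC(CCNC(=O)C(=O)c1c[nH]c2cc(Br)ccc12)OCC | intermediate
5 | 2-(6-bromo-1H-indol-3-yl)-2-oxo-N-(3-oxopropyl)acetamide | O=CCCNC(=O)C(=O)c1c[nH]c2cc(Br)ccc12 | intermediate
6 | butane-1,4-diamine | NCCCCN | starting material
7 | N-{(3E)-3-[(4-aminobutyl)imino]propyl}-2-(6-bromo-1H-indol-3-yl)-2-oxoacetamide | NCCCC/N=C/CCNC(=O)C(=O)c1c[nH]c2cc(Br)ccc12 | intermediate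
8 | didemnidine B, N-{3-[(4-aminobutyl)amino]propyl}-2-(6-bromo-1H-indol-3-yl)-2-oxoacetamide | NCCCCNCCCNC(=O)C(=O)c1c[nH]c2cc(Br)ccc12 | target

**Step count**

Total steps: 3. Longest linear sequence: 3 steps (from 6-bromoindole 1).

**Steps most likely to fail**

Step 3 (riskiest). What may go wrong: a second alkylation of the new secondary amine or of the distal NH2 by further aldehyde, slow condensation of the excess diamine at the keto carbonyl, and loss of the very polar product while it is separated from the tenfold excess of 6. The fallback sets out from aldehyde 5 and replaces the free diamine by its commercially available mono-carbamate, tert-butyl (4-aminobutyl)carbamate (1.2 equiv). Condensation in THF over 3 Å molecular sieves should give the Boc-protected aldimine tert-butyl N-{4-[(E)-{3-[2-(6-bromo-1H-indol-3-yl)-2-oxoacetamido]propylidene}amino]butyl}carbamate F1. Reduction in the same flask with NaBH(OAc)3/AcOH should give the Boc-protected triamine tert-butyl N-[4-({3-[2-(6-bromo-1H-indol-3-yl)-2-oxoacetamido]propyl}amino)butyl]carbamate F2, which is lipophilic enough for ordinary silica chromatography. TFA in CH2Cl2 (0 °C → rt) followed by a basic ion-exchange work-up then removes the carbamate and returns the route at target 8. The key bond is formed in the same way; only the distal nitrogen is masked.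

Step 2. What may go wrong: aldol self-condensation or oligomerisation of the liberated β-amido aldehyde, or loss of the amide by retro-Michael-type elimination, during aqueous acid treatment, extraction and concentration. The fallback reaches the aldehyde from the alcohol oxidation level and sets out from acid chloride 3, generated from 1 as in step 1. Quenching 3 with 3-aminopropan-1-ol and Et3N in THF at 0 °C (the amine reacts in preference to the hydroxyl) should give the storable alcohol 2-(6-bromo-1H-indol-3-yl)-N-(3-hydroxypropyl)-2-oxoacetamide F3. Oxidation with Dess–Martin periodinane in CH2Cl2/THF at rt under anhydrous, non-aqueous conditions should give the aldehyde, and after filtration the solution is carried directly into step 3. The fallback comes back to the route at 5.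

Step 1. What may go wrong: incomplete C3 acylation of the bromine-deactivated indole, and consumption of the aminoacetal (oxamide formation) or cleavage of its acetal by residual oxalyl chloride and HCl in the one-flask procedure. The fallback separates acylation from amide formation and sets out from 1. Et2AlCl-promoted Friedel–Crafts acylation with methyl chlorooxoacetate (CH2Cl2, 0 °C) should give the crystalline keto ester methyl 2-(6-bromo-1H-indol-3-yl)-2-oxoacetate F4, which can be purified. Aminolysis of this activated α-keto ester with 2 in MeOH at 60 °C, with no acid present, should then give the acetal amide, and the fallback comes back to the route at 4.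

**Further compounds**

F1 | step 3 | tert-butyl N-{4-[(E)-{3-[2-(6-bromo-1H-indol-3-yl)-2-oxoacetamido]propylidene}amino]butyl}carbamate | CC(C)(C)OC(=O)NCCCC/N=C/CCNC(=O)C(=O)c1c[nH]c2cc(Br)ccc12
F2 | step 3 | tert-butyl N-[4-({3-[2-(6-bromo-1H-indol-3-yl)-2-oxoacetamido]propyl}amino)butyl]carbamate | CC(C)(C)OC(=O)NCCCCNCCCNC(=O)C(=O)c1c[nH]c2cc(Br)ccc12
F3 | step 2 | 2-(6-bromo-1H-indol-3-yl)-N-(3-hydroxypropyl)-2-oxoacetamide | OCCCNC(=O)C(=O)c1c[nH]c2cc(Br)ccc12
F4 | step 1 | methyl 2-(6-bromo-1H-indol-3-yl)-2-oxoacetate | COC(=O)C(=O)c1c[nH]c2cc(Br)ccc12
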